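**Plan**
- Retrosynthesis cuts, in order: the chalcone Cα=Cβ bond (Claisen–Schmidt); the C4–C5 σ-bond of the heptenyl chain (C4 = the CH2 beside carbinol C3, C5 = the vinylic CH of the C5=C6 alkene); the C7–C3' bond to ring A (Negishi); the C7–alkyne bond (acetylide addition).
- Enabling feature: the (E)-homoallylic alcohol O–C3–C4–C5=C6. O–C3–C4 is a terminal epoxide in disguise and C5 an alkenyl iodide carbon, so two electrophilic carbons can be joined reductively at nickel (a like-polarity union). No organometallic has to be made beside the ring A ketone.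
- Forward: ring A acetophenone → 3'-iodide → arylzinc → enantioconvergent Ni/pybox arylation of a racemic propargylic carbonate (sets C7) → terminal alkyne → (E)-alkenyl iodide (fragment 1). Separately, aryl bromide → butenylarene → epoxide → resolved (S)-epoxide (fragment 2). Then union, aldol condensation with the ring B aldehyde, and removal of five MOM groups.
- Stereochemistry: C7 (R) by catalyst control in the Negishi step; C3 (S) from the hydrolytic kinetic resolution, untouched because the union takes place at the epoxide CH2; C5=C6 (E) from syn-hydrostannation with stereoretentive iodination and coupling; the enone (E) is thermodynamic.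

Key step: step 11

Assumption: the pybox antipode that delivers (R)-9 cannot be predicted for this doubly ortho-substituted arylzinc and is to be assigned on a test coupling; 1, 5 and 13 are taken as commercial.

**Route**

Step 1
Reactants: 1 1-(2,4-dihydroxy-6-methoxyphenyl)ethan-1-one
Product: 2 1-[2-hydroxy-6-methoxy-4-(methoxymethoxy)phenyl]ethan-1-one
Conditions: MOMCl (1.1 equiv), K2CO3, acetone, 0 °C → rt
Reagents that add atoms: chloromethyl methyl ether, COCCl
Why: Williamson-type MOM protection should take place only at the 4'-OH, which is para to the acetyl group, more acidic and not chelated, while the hydrogen-bonded 2'-OH stays free.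

Step 2
Reactants: 2 1-[2-hydroxy-6-methoxy-4-(methoxymethoxy)phenyl]ethan-1-one
Product: 3 1-[2-hydroxy-3-iodo-6-methoxy-4-(methoxymethoxy)phenyl]ethan-1-one
Conditions: NIS (1.05 equiv), MeCN, 0 °C → rt, dark
Reagents that add atoms: N-iodosuccinimide, O=C1CCC(=O)N1I
Why: Electrophilic aromatic iodination should go to C3', ortho to the free chelated phenol (and ortho to OMOM, para to OMe), as is usual for 2'-hydroxy-4',6'-dialkoxyacetophenones; a minor 5'-isomer would be removed by chromatography.

Step 3
Reactants: 3 1-[2-hydroxy-3-iodo-6-methoxy-4-(methoxymethoxy)phenyl]ethan-1-one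
Product: 4 1-[3-iodo-6-methoxy-2,4-bis(methoxymethoxy)phenyl]ethan-1-one
Conditions: NaH (1.1 equiv), MOMCl (1.3 equiv), DMF, 0 °C
Reagents that add atoms: chloromethyl methyl ether, COCCl
Why: The hindered chelated phenol is deprotonated irreversibly (far more acidic than the methyl ketone) and the naked phenoxide is O-alkylated by MOMCl (Williamson-type acetal formation).

Step 4
Reactants: 5 4-(methoxymethoxy)benzaldehyde
Product: 7 methyl 1-[4-(methoxymethoxy)phenyl]-3-(trimethylsilyl)prop-2-yn-1-yl carbonate (racemic), via lithium propargylic alkoxide 6 (not isolated)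
Conditions: ethynyltrimethylsilane, n-BuLi, THF, −78 °C; then ClCO2Me, −78 → 0 °C
Reagents that add atoms: ethynyltrimethylsilane, C#C[Si](C)(C)C; methyl chloroformate, COC(=O)Cl
Why: 1,2-Addition of the lithium acetylide to the aldehyde gives alkoxide 6, which is acylated in the same flask, so the ionisable p-alkoxybenzylic propargylic alcohol is never handled.

Step 5
Reactants: 4 1-[3-iodo-6-methoxy-2,4-bis(methoxymethoxy)phenyl]ethan-1-one; 7 methyl 1-[4-(methoxymethoxy)phenyl]-3-(trimethylsilyl)prop-2-yn-1-yl carbonate (racemic)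
Product: 9 1-{6-methoxy-2,4-bis(methoxymethoxy)-3-[(1R)-1-[4-(methoxymethoxy)phenyl]-3-(trimethylsilyl)prop-2-yn-1-yl]phenyl}ethan-1-one, via arylzinc iodide 8 (not isolated)
Conditions: Zn dust, LiCl, THF, 25–40 °C; then 7, NiCl2·glyme (10 mol %), indanyl-pybox (13 mol %, antipode giving R), DME, −20 °C
Reagents that add atoms: none
Why: Enantioconvergent nickel/pybox Negishi arylation of a racemic propargylic carbonate: both enantiomers of 7 pass through the same propargylic radical and the chiral nickel complex decides the face to which the aryl group of the ketone-tolerant arylzinc 8 is delivered, which should set C7 as (R).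

Step 6
Reactants: 9 1-{6-methoxy-2,4-bis(methoxymethoxy)-3-[(1R)-1-[4-(methoxymethoxy)phenyl]-3-(trimethylsilyl)prop-2-yn-1-yl]phenyl}ethan-1-one
Product: 10 1-{6-methoxy-2,4-bis(methoxymethoxy)-3-[(1R)-1-[4-(methoxymethoxy)phenyl]prop-2-yn-1-yl]phenyl}ethan-1-one
Conditions: K2CO3 (0.2 equiv), MeOH, 0 °C, short reaction time
Reagents that add atoms: none
Why: Methoxide-catalysed protodesilylation of the alkynylsilane is fast at 0 °C, conditions under which the doubly benzylic propargylic C7–H should not be removed (no allene formation, no racemisation).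

Step 7
Reactants: 10 1-{6-methoxy-2,4-bis(methoxymethoxy)-3-[(1R)-1-[4-(methoxymethoxy)phenyl]prop-2-yn-1-yl]phenyl}ethan-1-one
Product: 12 1-{3-[(1R,2E)-3-iodo-1-[4-(methoxymethoxy)phenyl]prop-2-en-1-yl]-6-methoxy-2,4-bis(methoxymethoxy)phenyl}ethan-1-one, via E-alkenylstannane 11 (not isolated)
Conditions: Bu3SnH (1.1 equiv, slow addition), PdCl2(PPh3)2 (2 mol %), THF, 0 °C; then I2 (1.1 equiv), CH2Cl2, 0 °C
Reagents that add atoms: iodine, II
Why: Palladium-catalysed syn-hydrostannation puts tin on the terminal carbon, away from the bulky diarylmethyl group, and leaves the hindered aryl ketone alone; iododestannylation then proceeds with retention to the (E)-alkenyl iodide and is much faster than iodination of the arenes.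

Step 8
Reactants: 13 1-bromo-4-(methoxymethoxy)benzene
Product: 14 1-(but-3-en-1-yl)-4-(methoxymethoxy)benzene
Conditions: but-3-en-1-ylmagnesium bromide (1.3 equiv), PdCl2(dppf) (2 mol %), THF, reflux
Reagents that add atoms: but-3-en-1-ylmagnesium bromide, C=CCC[Mg]Br
Why: Kumada coupling of an aryl bromide with a primary alkyl Grignard reagent; the wide-bite-angle dppf ligand favours reductive elimination over β-hydride elimination.

Step 9
Reactants: 14 1-(but-3-en-1-yl)-4-(methoxymethoxy)benzene
Product: 15 2-{2-[4-(methoxymethoxy)phenyl]ethyl}oxirane (racemic)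
Conditions: mCPBA (1.2 equiv), CH2Cl2, 0 °C → rt
Reagents that add atoms: 3-chloroperoxybenzoic acid, OOC(=O)c1cccc(Cl)c1
Why: Prilezhaev epoxidation of the terminal alkene; the aryl MOM ether is inert to the peracid.

Step 10
Reactants: 15 2-{2-[4-(methoxymethoxy)phenyl]ethyl}oxirane (racemic)
Product: 16 (2S)-2-{2-[4-(methoxymethoxy)phenyl]ethyl}oxirane
Conditions: (S,S)-(salen)Co(OAc) (0.5 mol %), H2O (0.55 equiv), THF, 0 °C → rt
Reagents that add atoms: none
Why: Hydrolytic kinetic resolution: the trivalent cobalt salen complex with the (S,S) ligand hydrolyses the (R)-epoxide of a simple alkyl oxirane much faster, so the (S)-epoxide that becomes C3 should be recovered in high enantiomeric purity.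

Step 11
Reactants: 12 1-{3-[(1R,2E)-3-iodo-1-[4-(methoxymethoxy)phenyl]prop-2-en-1-yl]-6-methoxy-2,4-bis(methoxymethoxy)phenyl}ethan-1-one; 16 (2S)-2-{2-[4-(methoxymethoxy)phenyl]ethyl}oxirane (1.5 equiv)
Product: 18 1-{3-[(1R,2E,5S)-5-hydroxy-1,7-bis[4-(methoxymethoxy)phenyl]hept-2-en-1-yl]-6-methoxy-2,4-bis(methoxymethoxy)phenyl}ethan-1-one, via iodohydrin 17 (not isolated)
Conditions: NiCl2·glyme (10 mol %), 2,2'-bipyridine (10 mol %), NaI (25 mol %), Et3N·HCl (1 equiv), Zn dust (2 equiv), DMPU, rt
Reagents that add atoms: none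
Why: Iodide (NaI, with Et3N·HCl as proton source) opens epoxide 16 by SN2 attack at the unsubstituted C4 to give iodohydrin 17, whose C–I bond is reduced by low-valent nickel to a primary C4 radical; zerovalent nickel meanwhile inserts into the alkenyl C5–I bond of 12, the alkenylnickel captures the radical, reductive elimination forges C4–C5 and zinc returns nickel to the zerovalent state. The closest known reaction type is the nickel/bipyridine-catalysed reductive cross-electrophile coupling of aryl or alkenyl halides with terminal epoxides under iodide co-catalysis. No ring is closed and no stereocentre is created: C3 (S) is carried over from 16 because only the CH2 terminus reacts, C7 (R) is a spectator, and the E geometry of C5=C6 is that of 12 because insertion and reductive elimination at an alkenyl carbon go with retention. The step needs opening at the terminal epoxide carbon, secured by the SN2 preference of iodide, and cross- over homo-coupling, secured by the different activation modes of the two electrophiles (two-electron insertion at the sp2 C–I bond, radical formation at the sp3 C–I bond) and the excess of 16. The aryl methyl ketone, the four MOM acetals and the hydroxyl that is formed are inert to zinc and to the nickel species, which is why a reductive union is preferred to an alkenyl-metal route.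

Step 12
Reactants: 18 1-{3-[(1R,2E,5S)-5-hydroxy-1,7-bis[4-(methoxymethoxy)phenyl]hept-2-en-1-yl]-6-methoxy-2,4-bis(methoxymethoxy)phenyl}ethan-1-one; 5 4-(methoxymethoxy)benzaldehyde
Product: 19 (2E)-1-{3-[(1R,2E,5S)-5-hydroxy-1,7-bis[4-(methoxymethoxy)phenyl]hept-2-en-1-yl]-6-methoxy-2,4-bis(methoxymethoxy)phenyl}-3-[4-(methoxymethoxy)phenyl]prop-2-en-1-one
Conditions: KOH (50 % aq.), EtOH, rt
Reagents that add atoms: none
Why: Claisen–Schmidt condensation of the methyl ketone with a non-enolisable aldehyde gives the (E)-enone after E1cB dehydration; hydroxide is far too weak a base to remove the C7–H or to move the C5=C6 bond.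

Step 13
Reactants: 19 (2E)-1-{3-[(1R,2E,5S)-5-hydroxy-1,7-bis[4-(methoxymethoxy)phenyl]hept-2-en-1-yl]-6-methoxy-2,4-bis(methoxymethoxy)phenyl}-3-[4-(methoxymethoxy)phenyl]prop-2-en-1-one
Product: 20 epicalyxin B, (2E)-1-{2,4-dihydroxy-3-[(1R,2E,5S)-5-hydroxy-1,7-bis(4-hydroxyphenyl)hept-2-en-1-yl]-6-methoxyphenyl}-3-(4-hydroxyphenyl)prop-2-en-1-one
Conditions: HCl (3 M aq., small excess), MeOH, rt, monitored closely
Reagents that add atoms: none
Why: Acid-catalysed transacetalisation to methanol removes all five aryl MOM groups at room temperature, conditions under which 2'-hydroxy-6'-methoxychalcones of this ring A type are known to survive without closing to the flavanone.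

**Compound list**
1 | 1-(2,4-dihydroxy-6-methoxyphenyl)ethan-1-one | CC(=O)c1c(O)cc(O)cc1OC | starting material
2 | 1-[2-hydroxy-6-methoxy-4-(methoxymethoxy)phenyl]ethan-1-one | CC(=O)c1c(O)cc(OCOC)cc1OC | intermediate
3 | 1-[2-hydroxy-3-iodo-6-methoxy-4-(methoxymethoxy)phenyl]ethan-1-one | CC(=O)c1c(O)c(I)c(OCOC)cc1OC | intermediate
4 | 1-[3-iodo-6-methoxy-2,4-bis(methoxymethoxy)phenyl]ethan-1-one | CC(=O)c1c(OCOC)c(I)c(OCOC)cc1OC | intermediate
5 | 4-(methoxymethoxy)benzaldehyde | COCOc1ccc(C=O)cc1 | starting material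
6 | lithium 1-[4-(methoxymethoxy)phenyl]-3-(trimethylsilyl)prop-2-yn-1-olate (racemic) | COCOc1ccc(C([O-])C#C[Si](C)(C)C)cc1.[Li+] | intermediate
7 | methyl 1-[4-(methoxymethoxy)phenyl]-3-(trimethylsilyl)prop-2-yn-1-yl carbonate (racemic) | COCOc1ccc(C(OC(=O)OC)C#C[Si](C)(C)C)cc1 | intermediate
8 | [3-acetyl-4-methoxy-2,6-bis(methoxymethoxy)phenyl]zinc iodide | CC(=O)c1c(OCOC)c([Zn]I)c(OCOC)cc1OC | intermediate
9 | 1-{6-methoxy-2,4-bis(methoxymethoxy)-3-[(1R)-1-[4-(methoxymethoxy)phenyl]-3-(trimethylsilyl)prop-2-yn-1-yl]phenyl}ethan-1-one | COc1cc(OCOC)c([C@H](C#C[Si](C)(C)C)c2ccc(OCOC)cc2)c(OCOC)c1C(C)=O | intermediate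
10 | 1-{6-methoxy-2,4-bis(methoxymethoxy)-3-[(1R)-1-[4-(methoxymethoxy)phenyl]prop-2-yn-1-yl]phenyl}ethan-1-one | COc1cc(OCOC)c([C@H](C#C)c2ccc(OCOC)cc2)c(OCOC)c1C(C)=O | intermediate
11 | tributyl{(1E,3R)-3-[3-acetyl-4-methoxy-2,6-bis(methoxymethoxy)phenyl]-3-[4-(methoxymethoxy)phenyl]prop-1-en-1-yl}stannane | COc1cc(OCOC)c([C@H](/C=C/[Sn](CCCC)(CCCC)CCCC)c2ccc(OCOC)cc2)c(OCOC)c1C(C)=O | intermediate
12 | 1-{3-[(1R,2E)-3-iodo-1-[4-(methoxymethoxy)phenyl]prop-2-en-1-yl]-6-methoxy-2,4-bis(methoxymethoxy)phenyl}ethan-1-one | COc1cc(OCOC)c([C@H](/C=C/I)c2ccc(OCOC)cc2)c(OCOC)c1C(C)=O | intermediate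
13 | 1-bromo-4-(methoxymethoxy)benzene | COCOc1ccc(Br)cc1 | starting material
14 | 1-(but-3-en-1-yl)-4-(methoxymethoxy)benzene | COCOc1ccc(CCC=C)cc1 | intermediate
15 | 2-{2-[4-(methoxymethoxy)phenyl]ethyl}oxirane (racemic) | COCOc1ccc(CCC2CO2)cc1 | intermediate
16 | (2S)-2-{2-[4-(methoxymethoxy)phenyl]ethyl}oxirane | COCOc1ccc(CC[C@H]2CO2)cc1 | intermediate
17 | (2S)-1-iodo-4-[4-(methoxymethoxy)phenyl]butan-2-ol | COCOc1ccc(CC[C@H](O)CI)cc1 | intermediate
18 | 1-{3-[(1R,2E,5S)-5-hydroxy-1,7-bis[4-(methoxymethoxy)phenyl]hept-2-en-1-yl]-6-methoxy-2,4-bis(methoxymethoxy)phenyl}ethan-1-one | COc1cc(OCOC)c([C@H](/C=C/C[C@@H](O)CCc2ccc(OCOC)cc2)c2ccc(OCOC)cc2)c(OCOC)c1C(C)=O | intermediate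
19 | (2E)-1-{3-[(1R,2E,5S)-5-hydroxy-1,7-bis[4-(methoxymethoxy)phenyl]hept-2-en-1-yl]-6-methoxy-2,4-bis(methoxymethoxy)phenyl}-3-[4-(methoxymethoxy)phenyl]prop-2-en-1-one | COc1cc(OCOC)c([C@H](/C=C/C[C@@H](O)CCc2ccc(OCOC)cc2)c2ccc(OCOC)cc2)c(OCOC)c1C(=O)/C=C/c1ccc(OCOC)cc1 | intermediate
20 | epicalyxin B | COc1cc(O)c([C@H](/C=C/C[C@@H](O)CCc2ccc(O)cc2)c2ccc(O)cc2)c(O)c1C(=O)/C=C/c1ccc(O)cc1 | target

**Totals**
Total step count: 13. Longest linear sequence: 9 steps (1 → 2 → 3 → 4 → 9 → 10 → 12 → 18 → 19 → 20; steps 1, 2, 3, 5, 6, 7, 11, 12, 13).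

**Steps most likely to fail, with fallbacks**

Step 5. Transmetalation of the doubly ortho-substituted, acyl-deactivated arylzinc may be slow, the carbonate may ionise before it couples, and facial selection may be poor. Fallback, setting out from 5 and 2 and coming back at 9: 5 is treated with lithium (trimethylsilyl)acetylide and quenched with water to give the racemic propargylic alcohol F1. FeCl3-catalysed Friedel–Crafts propargylation of phenol 2 with F1 (MeCN, rt) should deliver the stabilised propargylic cation to C3', ortho to the free hydroxyl, giving the racemic propargylated phenol F2. MOM protection (NaH, MOMCl, DMF) gives the racemic silylalkyne F3, and preparative chromatography on a chiral stationary phase returns the route at 9. This replaces the hindered organometallic coupling by electrophilic substitution on the ring and catalyst control by resolution.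

Step 11. The alkenyl iodide may homocouple or be reduced, iodide opening of the epoxide may lag behind, and a nickel hydride may move the C5=C6 bond into conjugation with the C7 aryl groups. Fallback, setting out from 16 and 12 and coming back at 18: 16 is opened with LiI/AcOH in THF to the iodohydrin 17, now isolated, and silylated (TBSCl, imidazole) to the silyl ether F4. Zinc insertion (Zn dust, LiCl, THF) gives the alkylzinc iodide F5, which is joined to 12 by a Negishi coupling under Pd(PPh3)4 catalysis to the silyl ether F6. TBAF then returns the route at 18. The same C4–C5 bond is made, but by a polar nucleophile–electrophile coupling at palladium instead of a radical union of two electrophiles.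

Step 13. Protic acid may close the 2'-hydroxychalcone to the flavanone by oxa-Michael addition, ionise the doubly benzylic allylic C7 (epimerisation), or leave the hindered 2'-O-MOM in place. Fallback, setting out from 19 and coming back at 20: TMSOTf with 2,2'-bipyridyl in MeCN at 0 °C should exchange the five aryl MOM acetals for silyl ethers and silylate the C3 hydroxyl, giving the hexakis(trimethylsilyl) ether F7 without any protic acid. Stirring with water/MeOH (KF if needed) hydrolyses the silyl ethers at neutral pH and returns the route at 20.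

**Further compounds**
F1 | step 5 | 1-[4-(methoxymethoxy)phenyl]-3-(trimethylsilyl)prop-2-yn-1-ol (racemic) | COCOc1ccc(C(O)C#C[Si](C)(C)C)cc1
F2 | step 5 | 1-{2-hydroxy-6-methoxy-4-(methoxymethoxy)-3-[1-[4-(methoxymethoxy)phenyl]-3-(trimethylsilyl)prop-2-yn-1-yl]phenyl}ethan-1-one (racemic) | COc1cc(OCOC)c(C(C#C[Si](C)(C)C)c2ccc(OCOC)cc2)c(O)c1C(C)=O
F3 | step 5 | 1-{6-methoxy-2,4-bis(methoxymethoxy)-3-[1-[4-(methoxymethoxy)phenyl]-3-(trimethylsilyl)prop-2-yn-1-yl]phenyl}ethan-1-one (racemic 9) | COc1cc(OCOC)c(C(C#C[Si](C)(C)C)c2ccc(OCOC)cc2)c(OCOC)c1C(C)=O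
F4 | step 11 | tert-butyl({(2S)-1-iodo-4-[4-(methoxymethoxy)phenyl]butan-2-yl}oxy)dimethylsilane | COCOc1ccc(CC[C@H](O[Si](C)(C)C(C)(C)C)CI)cc1
F5 | step 11 | {(2S)-2-[(tert-butyldimethylsilyl)oxy]-4-[4-(methoxymethoxy)phenyl]butyl}zinc iodide | COCOc1ccc(CC[C@H](O[Si](C)(C)C(C)(C)C)C[Zn]I)cc1
F6 | step 11 | tert-butyldimethylsilyl ether of 18 at the C3 hydroxyl | COc1cc(OCOC)c([C@H](/C=C/C[C@@H](O[Si](C)(C)C(C)(C)C)CCc2ccc(OCOC)cc2)c2ccc(OCOC)cc2)c(OCOC)c1C(C)=O
F7 | step 13 | hexakis(trimethylsilyl) ether of 20 | COc1cc(O[Si](C)(C)C)c([C@H](/C=C/C[C@@H](O[Si](C)(C)C)CCc2ccc(O[Si](C)(C)C)cc2)c2ccc(O[Si](C)(C)C)cc2)c(O[Si](C)(C)C)c1C(=O)/C=C/c1ccc(O[Si](C)(C)C)cc1
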